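**Strategy.** The N-heterocycle (ring B) is disconnected at N2–C1. C1 is the benzylic carbon on C8a of the dimethoxy ring A and is the sixth atom of the chain N2–C3–C4–C4a–C8a–C1, so a C8a acetyl group and a C3 primary amine are set to condense. The precursor is an open-chain biaryl: ring A carries the naphthyl group at C5, an acetyl group and, between them, a Boc-protected (S)-2-aminopropyl chain taken from an L-alaninol sulfamidate. Boc cleavage unmasks the amine and closes ring B in the same operation by cyclodehydration to the C1=N2 imine; its planar C1 is then reduced under 1,3-induction from C3 to the trans-1,3-dimethyl array.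

Key step: step 9

Assumption: the target does not define the configuration of the hindered C5–C1′ biaryl axis, so no axial control is attempted and compounds 18–22 are carried as mixtures of the two axis epimers, both (S) at C3 and, in 22, (1S,3S).

**Step 1**
Reactants: 1 N,N-diethyl-2-methoxybenzamide
Product: 4 N,N-diethyl-2-methoxy-6-(2-methylallyl)benzamide, via ortho-lithiated amide 2 (not isolated), via arylmagnesium bromide 3 (not isolated)
Conditions: s-BuLi, TMEDA, THF, −78 °C; MgBr2·OEt2, −78 → 0 °C; then 3-bromo-2-methylprop-1-ene, 0 °C → rt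
Reagents that add atoms: 3-bromo-2-methylprop-1-ene, CC(=C)CBr
Why: Directed ortho-metalation by the tertiary amide (a stronger director than methoxy) lithiates C6, and transmetalation to magnesium should allow clean allylation without deprotonation of the benzylic–allylic CH2 of the product.

**Step 2**
Reactants: 4 N,N-diethyl-2-methoxy-6-(2-methylallyl)benzamide
Product: 6 8-methoxy-3-methylnaphthalen-1-ol, via lithium naphthoxide 5 (not isolated)
Conditions: LiN(iPr)2 (2.2 equiv), THF, 0 °C → rt
Reagents that add atoms: none
Why: Deprotonation of the benzylic–allylic CH2 gives an allyl anion whose terminal carbon attacks the amide carbonyl (anionic vinylogous acylation, six-membered ring), and loss of diethylamide with aromatisation should give the 1-naphthoxide, a known amide-based naphthol annulation.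

**Step 3**
Reactants: 6 8-methoxy-3-methylnaphthalen-1-ol
Product: 7 1,8-dimethoxy-3-methylnaphthalene
Conditions: NaH, MeI, DMF, 0 °C → rt
Reagents that add atoms: iodomethane, CI
Why: Williamson O-methylation, with NaH chosen to overcome the hydrogen bond of the naphthol to the peri methoxy group.

**Step 4**
Reactants: 7 1,8-dimethoxy-3-methylnaphthalene
Product: 8 1-bromo-4,5-dimethoxy-2-methylnaphthalene
Conditions: NBS (1.0 equiv), MeCN, 0 °C
Reagents that add atoms: N-bromosuccinimide, O=C1CCC(=O)N1Br
Why: Electrophilic aromatic bromination is expected para to a methoxy group at the position also activated by the adjacent methyl, the para position in the other ring lacking this alkyl activation.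

**Step 5**
Reactants: 9 3,5-dimethoxyphenylmagnesium chloride (1.0 M in THF); 10 tert-butyl (S)-4-methyl-1,2,3-oxathiazolidine-3-carboxylate 2,2-dioxide
Product: 12 tert-butyl (S)-(1-(3,5-dimethoxyphenyl)propan-2-yl)carbamate, via N-sulfate magnesium salt 11 (not isolated)
Conditions: CuI (10 mol %), THF, −20 °C → rt; then 10% aq citric acid, rt
Reagents that add atoms: none
Why: Copper-catalysed SN2 opening of the cyclic sulfamidate occurs at the unsubstituted O-bearing CH2, so the L-alaninol stereocenter (future C3, S) is carried over untouched, and mild acid hydrolyses the N-sulfate without cleaving the Boc group.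

**Step 6**
Reactants: 12 tert-butyl (S)-(1-(3,5-dimethoxyphenyl)propan-2-yl)carbamate
Product: 13 tert-butyl (S)-(1-(2,6-dibromo-3,5-dimethoxyphenyl)propan-2-yl)carbamate
Conditions: NBS (2.1 equiv), MeCN, 0 °C → rt
Reagents that add atoms: N-bromosuccinimide, O=C1CCC(=O)N1Br
Why: Twofold electrophilic aromatic bromination should occur at the two equivalent positions ortho to the side chain, each para to one methoxy and ortho to the other, in preference to the hindered position between the methoxy groups.

**Step 7**
Reactants: 13 tert-butyl (S)-(1-(2,6-dibromo-3,5-dimethoxyphenyl)propan-2-yl)carbamate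
Product: 15 tert-butyl (S)-(1-(2-acetyl-6-bromo-3,5-dimethoxyphenyl)propan-2-yl)carbamate, via N,C-dilithio species 14 (not isolated)
Conditions: n-BuLi (2.05 equiv), THF, −78 °C; then MeC(O)N(OMe)Me, −78 → 0 °C
Reagents that add atoms: N-methoxy-N-methylacetamide, CC(=O)N(C)OC
Why: After N–H deprotonation, bromine–lithium exchange of one of the two constitutionally equivalent bromides and acylation with the N-methoxy-N-methyl amide (chelated tetrahedral intermediate, no over-addition) should install the C1 acetyl group.

**Step 8**
Reactants: 8 1-bromo-4,5-dimethoxy-2-methylnaphthalene; 15 tert-butyl (S)-(1-(2-acetyl-6-bromo-3,5-dimethoxyphenyl)propan-2-yl)carbamate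
Product: 18 tert-butyl (S)-(1-(2-acetyl-6-(4,5-dimethoxy-2-methylnaphthalen-1-yl)-3,5-dimethoxyphenyl)propan-2-yl)carbamate, via naphthyllithium 16 (not isolated), via naphthylzinc chloride 17 (not isolated)
Conditions: 8 (2 equiv), n-BuLi, THF, −78 °C; ZnCl2, −78 °C → rt; then 15, Pd2(dba)3 (2.5 mol %), RuPhos (10 mol %), THF/NMP, 70 °C
Reagents that add atoms: none
Why: Negishi coupling with a bulky dialkylbiarylphosphine is suited to tetra-ortho-substituted biaryls and, being base-free, should tolerate the ketone and the carbamate N–H.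

**Step 9**
Reactants: 18 tert-butyl (S)-(1-(2-acetyl-6-(4,5-dimethoxy-2-methylnaphthalen-1-yl)-3,5-dimethoxyphenyl)propan-2-yl)carbamate
Product: 20 (S)-5-(4,5-dimethoxy-2-methylnaphthalen-1-yl)-6,8-dimethoxy-1,3-dimethyl-3,4-dihydroisoquinoline, via amino ketone hydrochloride 19 (not isolated)
Conditions: 4 M HCl in dioxane, CH2Cl2, 0 °C → rt; then sat. aq NaHCO3, CH2Cl2, rt (4 Å MS)
Reagents that add atoms: none
Why: Acidolysis of the Boc group (loss of CO2 and 2-methylpropene) frees the C3 primary amine, which on neutralisation adds to the acetyl carbonyl on C8a, and the hemiaminal dehydrates to the C1=N2 ketimine. The closest known reaction type is the intramolecular amine–ketone condensation that gives 1-methyl-3,4-dihydroisoquinolines, the same cyclic imines otherwise reached by Bischler–Napieralski closure. Ring B closes by 6-exo-trig attack of N2 on the carbonyl carbon, the C=N bond becoming endocyclic after loss of water. No stereocenter is formed: C3 (S) is neither ionised nor enolisable under these conditions, and C1 is deliberately left planar for the next step. The step needs only chemoselectivity for intramolecular condensation, which the six-atom relationship of N2 and C1 through C3–C4–C4a–C8a secures; the ketimine is stabilised by conjugation with ring A and cannot aromatise because C3 and C4 are sp3.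

**Step 10**
Reactants: 20 (S)-5-(4,5-dimethoxy-2-methylnaphthalen-1-yl)-6,8-dimethoxy-1,3-dimethyl-3,4-dihydroisoquinoline
Product: 22 (1S,3S)-5-(4,5-dimethoxy-2-methylnaphthalen-1-yl)-6,8-dimethoxy-1,3-dimethyl-1,2,3,4-tetrahydroisoquinoline, via imine–AlMe3 adduct 21 (not isolated)
Conditions: AlMe3 (3 equiv), THF, −78 °C; then LiAlH4, −78 → −40 °C
Reagents that add atoms: none
Why: Lewis-acid-directed hydride reduction of a cyclic imine with 1,3-induction, in which AlMe3 on N2 should force the C3 methyl pseudoaxial so that axial hydride attack puts the new C1–H on the face of that methyl and the two methyl groups trans (1S,3S), the established trans-selective protocol for 1,3-dimethyl-3,4-dihydroisoquinolines.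

**Compound list**

1 | N,N-diethyl-2-methoxybenzamide | CCN(CC)C(=O)c1ccccc1OC | starting material
2 | N,N-diethyl-2-lithio-6-methoxybenzamide | CCN(CC)C(=O)c1c(OC)cccc1[Li] | intermediate
3 | (2-(diethylcarbamoyl)-3-methoxyphenyl)magnesium bromide | CCN(CC)C(=O)c1c(OC)cccc1[Mg]Br | intermediate
4 | N,N-diethyl-2-methoxy-6-(2-methylallyl)benzamide | CCN(CC)C(=O)c1c(OC)cccc1CC(C)=C | intermediate
5 | lithium 8-methoxy-3-methylnaphthalen-1-olate | [Li+].[O-]c1cc(C)cc2cccc(OC)c12 | intermediate
6 | 8-methoxy-3-methylnaphthalen-1-ol | Oc1cc(C)cc2cccc(OC)c12 | intermediate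
7 | 1,8-dimethoxy-3-methylnaphthalene | COc1cc(C)cc2cccc(OC)c12 | intermediate
8 | 1-bromo-4,5-dimethoxy-2-methylnaphthalene | COc1cc(C)c(Br)c2cccc(OC)c12 | intermediate
9 | 3,5-dimethoxyphenylmagnesium chloride | COc1cc(OC)cc([Mg]Cl)c1 | starting material
10 | tert-butyl (S)-4-methyl-1,2,3-oxathiazolidine-3-carboxylate 2,2-dioxide | C[C@H]1COS(=O)(=O)N1C(=O)OC(C)(C)C | starting material
11 | chloromagnesium (S)-N-(tert-butoxycarbonyl)-N-(1-(3,5-dimethoxyphenyl)propan-2-yl)sulfamate | COc1cc(OC)cc(C[C@H](C)N(C(=O)OC(C)(C)C)S(=O)(=O)O[Mg]Cl)c1 | intermediate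
12 | tert-butyl (S)-(1-(3,5-dimethoxyphenyl)propan-2-yl)carbamate | COc1cc(OC)cc(C[C@H](C)NC(=O)OC(C)(C)C)c1 | intermediate
13 | tert-butyl (S)-(1-(2,6-dibromo-3,5-dimethoxyphenyl)propan-2-yl)carbamate | COc1cc(OC)c(Br)c(C[C@H](C)NC(=O)OC(C)(C)C)c1Br | intermediate
14 | N,C-dilithio derivative of 13 (N-lithio carbamate, 2-lithio-6-bromoarene) | COc1cc(OC)c([Li])c(C[C@H](C)N([Li])C(=O)OC(C)(C)C)c1Br | intermediate
15 | tert-butyl (S)-(1-(2-acetyl-6-bromo-3,5-dimethoxyphenyl)propan-2-yl)carbamate | COc1cc(OC)c(C(C)=O)c(C[C@H](C)NC(=O)OC(C)(C)C)c1Br | intermediate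
16 | (4,5-dimethoxy-2-methylnaphthalen-1-yl)lithium | COc1cc(C)c([Li])c2cccc(OC)c12 | intermediate
17 | (4,5-dimethoxy-2-methylnaphthalen-1-yl)zinc chloride | COc1cc(C)c([Zn]Cl)c2cccc(OC)c12 | intermediate
18 | tert-butyl (S)-(1-(2-acetyl-6-(4,5-dimethoxy-2-methylnaphthalen-1-yl)-3,5-dimethoxyphenyl)propan-2-yl)carbamate (both axis epimers) | COc1cc(OC)c(C(C)=O)c(C[C@H](C)NC(=O)OC(C)(C)C)c1-c1c(C)cc(OC)c2c(OC)cccc12 | intermediate
19 | (S)-1-(2-acetyl-6-(4,5-dimethoxy-2-methylnaphthalen-1-yl)-3,5-dimethoxyphenyl)propan-2-aminium chloride | COc1cc(OC)c(C(C)=O)c(C[C@H](C)[NH3+])c1-c1c(C)cc(OC)c2c(OC)cccc12.[Cl-] | intermediate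
20 | (S)-5-(4,5-dimethoxy-2-methylnaphthalen-1-yl)-6,8-dimethoxy-1,3-dimethyl-3,4-dihydroisoquinoline (both axis epimers) | COc1cc(OC)c2c(c1-c1c(C)cc(OC)c3c(OC)cccc13)C[C@H](C)N=C2C | intermediate
21 | N2–AlMe3 adduct of 20 | COc1cc(OC)c2c(c1-c1c(C)cc(OC)c3c(OC)cccc13)C[C@H](C)[N+]([Al-](C)(C)C)=C2C | intermediate
22 | (1S,3S)-5-(4,5-dimethoxy-2-methylnaphthalen-1-yl)-6,8-dimethoxy-1,3-dimethyl-1,2,3,4-tetrahydroisoquinoline | COc1cc(OC)c2c(c1-c1c(C)cc(OC)c3c(OC)cccc13)C[C@H](C)N[C@H]2C | target

**Step count.** Total: 10 steps. Longest linear sequence: 7 steps (steps 1, 2, 3, 4, 8, 9, 10).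

**Steps most likely to fail**

Step 8 (biaryl coupling). Transmetalation and reductive elimination at the tetra-ortho-substituted centre may be slower than protonation of the naphthylzinc reagent by the carbamate N–H and hydrodehalogenation of 15, so that the coupling stalls. The fallback removes the N–H before the coupling by running the ring closure first. Setting out from 15, HCl in dioxane followed by NaHCO3 should give, through (S)-1-(2-acetyl-6-bromo-3,5-dimethoxyphenyl)propan-2-aminium chloride F1, the cyclic imine (S)-5-bromo-6,8-dimethoxy-1,3-dimethyl-3,4-dihydroisoquinoline F2 by the same N2–C1 cyclodehydration. Setting out from 8, n-BuLi then B(OMe)3 and aqueous acid should give (4,5-dimethoxy-2-methylnaphthalen-1-yl)boronic acid F3. Suzuki–Miyaura coupling of F2 with F3 (Pd(OAc)2, SPhos, K3PO4, toluene/H2O, 100 °C) comes back to the route at 20.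

Step 10 (trans-selective reduction). Hydride delivery may lose facial selectivity if complexation of AlMe3 at the hindered N2 is incomplete or if the C5 naphthyl group shifts the half-chair population, so that the cis (1R,3S) epimer is co-formed. The fallback replaces substrate control by catalyst control. Asymmetric transfer hydrogenation of 20 with RuCl(p-cymene)[(R,R)-TsDPEN] and HCO2H/Et3N in MeCN uses the catalyst enantiomer expected to give the (1S) amine from 1-methyl-3,4-dihydroisoquinolines. It sets out from 20 and comes back at 22, and no new compound is made.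

Step 7 (mono-exchange and acylation). The hindered aryllithium 14 may act as a base towards the enolisable N-methoxy-N-methylacetamide, giving proton transfer in place of acylation, or exchange may run on at the second bromide. In the fallback, setting out from 13, 14 is generated as before but trapped with acetaldehyde, whose carbonyl addition should outrun enolisation. This should give tert-butyl ((2S)-1-(2-bromo-6-(1-hydroxyethyl)-3,5-dimethoxyphenyl)propan-2-yl)carbamate F4 as a mixture of carbinol epimers. Oxidation with Dess–Martin periodinane (CH2Cl2, NaHCO3) comes back to the route at 15.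

**Further compounds**

F1 | step 8 | (S)-1-(2-acetyl-6-bromo-3,5-dimethoxyphenyl)propan-2-aminium chloride | COc1cc(OC)c(C(C)=O)c(C[C@H](C)[NH3+])c1Br.[Cl-]
F2 | step 8 | (S)-5-bromo-6,8-dimethoxy-1,3-dimethyl-3,4-dihydroisoquinoline | COc1cc(OC)c2c(c1Br)C[C@H](C)N=C2C
F3 | step 8 | (4,5-dimethoxy-2-methylnaphthalen-1-yl)boronic acid | COc1cc(C)c(B(O)O)c2cccc(OC)c12
F0 | step 10 | none | none
F4 | step 7 | tert-butyl ((2S)-1-(2-bromo-6-(1-hydroxyethyl)-3,5-dimethoxyphenyl)propan-2-yl)carbamate | COc1cc(OC)c(C(C)O)c(C[C@H](C)NC(=O)OC(C)(C)C)c1Br
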